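**Retrosynthetic overview**
- Target ⇒ (1′R,2′S)-triol: the isovalerate goes on last, at the benzylic O‑1′ (O‑2′ is neopentyl-like, O‑3′ tertiary).
- Triol ⇒ trans-1′,2′-acetonide by hydrolysis.
- Aryl–C1′ bond ⇒ 6-bromo-7-methoxycoumarin plus the O–CH2 of a glycerate-derived dioxolane, joined by light-driven decatungstate HAT/nickel C(sp3)–H arylation; the purchased C2′ centre directs trans arylation and so sets C1′.
- Dioxolane carbinol ⇐ methyl (S)-glycerate acetonide + MeMgBr; bromocoumarin ⇐ 5-bromo-2-hydroxy-4-methoxybenzaldehyde (Wittig/lactonisation).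
- Ring order: benzene and dioxolane rings are bought; the pyranone ring is closed in step 2, before the coupling; no ring is formed afterwards.

Assumption: side-chain carbons are C1′ (aryl-bearing), C2′, C3′; reagents whose atoms end up in a product (MeMgBr, the Wittig ylide, isovaleric anhydride) are numbered as compounds, while catalysts, bases and solvents are not.

**Route**

Step 1
Reactants: 1 methyl (4S)-2,2-dimethyl-1,3-dioxolane-4-carboxylate; 2 methylmagnesium bromide
Product: 3 2-[(4S)-2,2-dimethyl-1,3-dioxolan-4-yl]propan-2-ol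
Conditions: MeMgBr (2.5 equiv), THF, 0 °C to rt; then sat. aq NH4Cl
Reagents that add atoms: methylmagnesium bromide (2), C[Mg]Br
Why: Double Grignard addition to the ester gives the tertiary carbinol, and the acetonide and the purchased stereocentre (the future C2′, S) are untouched under these basic conditions.

Step 2
Reactants: 4 5-bromo-2-hydroxy-4-methoxybenzaldehyde; 5 ethyl (triphenylphosphoranylidene)acetate
Product: 8 6-bromo-7-methoxy-2H-chromen-2-one, via E-cinnamate ester 6 (not isolated), via Z-cinnamate ester 7 (not isolated)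
Conditions: Ph3P=CHCO2Et (1.2 equiv), PhNEt2, reflux (215 °C), 4 h
Reagents that add atoms: ethyl (triphenylphosphoranylidene)acetate (5), CCOC(=O)C=P(c1ccccc1)(c1ccccc1)c1ccccc1
Why: Wittig olefination of the salicylaldehyde followed by thermal E→Z isomerisation and lactonisation with loss of ethanol (the classical one-pot coumarin synthesis) fixes Br at C6 and OMe at C7; aryl bromide and methyl ether are inert.

Step 3
Reactants: 8 6-bromo-7-methoxy-2H-chromen-2-one (limiting); 3 2-[(4S)-2,2-dimethyl-1,3-dioxolan-4-yl]propan-2-ol (3 equiv, excess recovered)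
Product: 10 6-[(4R,5S)-5-(2-hydroxypropan-2-yl)-2,2-dimethyl-1,3-dioxolan-4-yl]-7-methoxy-2H-chromen-2-one, via dioxolan-4-yl radical 9 (not isolated)
Conditions: (nBu4N)4W10O32 (2 mol%), NiBr2·dme (5 mol%), dtbbpy (5 mol%), K3PO4 (1.1 equiv), MeCN (0.05 M), 390 nm LEDs, 25 °C, Ar
Reagents that add atoms: none
Why: Proposed new method: site- and diastereoselective decatungstate/nickel C(sp3)–H arylation of a chiral 4-substituted acetonide, in which photoexcited decatungstate abstracts the hydridic, unhindered O–CH2 hydrogen of 3 (the tertiary ring C–H is shielded by the adjacent CMe2OH, and O–H and methyl C–H are mismatched) to give radical 9, which is captured by (dtbbpy)Ni(Ar)Br from oxidative addition of 8, and Ni(III) reductive elimination on the ring face anti to the bulky CMe2OH makes the purchased C2′ (S) centre set C1′ as R (trans-dioxolane), with reduced decatungstate turning Ni(I) over and phosphate taking up HBr; the closest known reaction type is decatungstate/Ni C–H arylation of cyclic ethers and of the unsubstituted ethylene-glycol acetonide, together with trans-selective Ni arylation of tartrate-derived dioxolanyl radicals.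

Step 4
Reactants: 10 6-[(4R,5S)-5-(2-hydroxypropan-2-yl)-2,2-dimethyl-1,3-dioxolan-4-yl]-7-methoxy-2H-chromen-2-one
Product: 11 6-[(1R,2S)-1,2,3-trihydroxy-3-methylbutyl]-7-methoxy-2H-chromen-2-one
Conditions: AcOH/H2O 4:1, 45 °C
Reagents that add atoms: none
Why: Mild acid hydrolysis of the isopropylidene acetal cleaves only at the acetal carbon, so both C–O stereocentres are retained, and the lactone and aryl methyl ether survive.

Step 5
Reactants: 11 6-[(1R,2S)-1,2,3-trihydroxy-3-methylbutyl]-7-methoxy-2H-chromen-2-one; 12 3-methylbutanoic anhydride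
Product: 13 (1R,2S)-2,3-dihydroxy-1-(7-methoxy-2-oxo-2H-chromen-6-yl)-3-methylbutyl 3-methylbutanoate
Conditions: (iBuCH2CO... i.e. isovaleric) anhydride (1.05 equiv), pyridine (3 equiv), DMAP (5 mol%), CH2Cl2, −20 °C; pH 7 buffer work-up
Reagents that add atoms: 3-methylbutanoic anhydride (12), CC(C)CC(=O)OC(=O)CC(C)C
Why: Kinetically regioselective DMAP-catalysed esterification, since the benzylic O‑1′ is the least hindered hydroxyl (O‑2′ is flanked by the quaternary carbinol, O‑3′ is tertiary), and no stereocentre is touched; the cold, base-poor conditions and neutral work-up suppress 1′→2′ acyl migration.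

**Compound list**
1 | methyl (4S)-2,2-dimethyl-1,3-dioxolane-4-carboxylate | CC1(C)OC[C@H](O1)C(=O)OC | starting material
2 | methylmagnesium bromide | C[Mg]Br | starting material
3 | 2-[(4S)-2,2-dimethyl-1,3-dioxolan-4-yl]propan-2-ol | CC1(C)OC[C@H](O1)C(C)(C)O | intermediate
4 | 5-bromo-2-hydroxy-4-methoxybenzaldehyde | COc1cc(O)c(C=O)cc1Br | starting material
5 | ethyl (triphenylphosphoranylidene)acetate | CCOC(=O)C=P(c1ccccc1)(c1ccccc1)c1ccccc1 | starting material
6 | ethyl (2E)-3-(5-bromo-2-hydroxy-4-methoxyphenyl)prop-2-enoate | CCOC(=O)/C=C/c1cc(Br)c(OC)cc1O | intermediate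
7 | ethyl (2Z)-3-(5-bromo-2-hydroxy-4-methoxyphenyl)prop-2-enoate | CCOC(=O)/C=C\c1cc(Br)c(OC)cc1O | intermediate
8 | 6-bromo-7-methoxy-2H-chromen-2-one | COc1cc2oc(=O)ccc2cc1Br | intermediate
9 | (5S)-5-(2-hydroxypropan-2-yl)-2,2-dimethyl-1,3-dioxolan-4-yl radical | CC1(C)O[CH][C@H](O1)C(C)(C)O | intermediate
10 | 6-[(4R,5S)-5-(2-hydroxypropan-2-yl)-2,2-dimethyl-1,3-dioxolan-4-yl]-7-methoxy-2H-chromen-2-one | COc1cc2oc(=O)ccc2cc1[C@@H](OC3(C)C)[C@H](O3)C(C)(C)O | intermediate
11 | 6-[(1R,2S)-1,2,3-trihydroxy-3-methylbutyl]-7-methoxy-2H-chromen-2-one | COc1cc2oc(=O)ccc2cc1[C@@H](O)[C@H](O)C(C)(C)O | intermediate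
12 | 3-methylbutanoic anhydride | CC(C)CC(=O)OC(=O)CC(C)C | starting material
13 | (1R,2S)-2,3-dihydroxy-1-(7-methoxy-2-oxo-2H-chromen-6-yl)-3-methylbutyl 3-methylbutanoate | COc1cc2oc(=O)ccc2cc1[C@@H](OC(=O)CC(C)C)[C@H](O)C(C)(C)O | target

**Step count and risks**
Total step count: 5. Longest linear sequence: 4 steps (1 → 3 → 4 → 5, or 2 → 3 → 4 → 5).

Most likely to fail:

1. Step 3 (the proposed new C–H arylation). Risks are:
   - hydrogen abstraction at the tertiary ring C–H, which would lower yield and erode ee;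
   - Giese addition of radical 9 to the coumarin C3=C4 bond;
   - coumarin [2+2] dimerisation under near-UV light;
   - slow coupling of an α-branched radical with an ortho-methoxy aryl–nickel.

   Fallback with known chemistry, setting out from 8 and returning at 10: dimethyl (4S,5S)-2,2-dimethyl-1,3-dioxolane-4,5-dicarboxylate F1 (purchased, D-tartrate series) is mono-saponified (KOH 1.0 equiv, MeOH, rt) to (4S,5S)-5-(methoxycarbonyl)-2,2-dimethyl-1,3-dioxolane-4-carboxylic acid F2. MeMgBr (3.5 equiv, THF, 0 °C) converts the remaining ester into the carbinol, giving (4S,5S)-5-(2-hydroxypropan-2-yl)-2,2-dimethyl-1,3-dioxolane-4-carboxylic acid F3. F3 and 8 are then joined by the established Ir/Ni decarboxylative arylation of α-oxy acids (Ir[dF(CF3)ppy]2(dtbbpy)PF6 1 mol%, NiCl2·dme 10 mol%, dtbbpy, Cs2CO3, DMF, 450 nm, rt). Here the radical is generated only at the carboxyl-bearing carbon, passes through the same radical 9, and couples trans to give 10.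

2. Step 5 (O‑1′ versus O‑2′ selectivity, over-acylation, acyl migration). Fallback setting out from 11 and returning at 13: 11 is equilibrated in dry acetone with cat. CSA and 4 Å sieves to the more substituted 2′,3′-acetonide 6-{(R)-hydroxy[(4S)-2,2,5,5-tetramethyl-1,3-dioxolan-4-yl]methyl}-7-methoxy-2H-chromen-2-one F4, which is expected to be favoured by the gem-dimethyl effect (co-formed 10 is resubjected). Its only free hydroxyl is O‑1′, so acylation with 12 (DMAP, pyridine, CH2Cl2) gives (R)-(7-methoxy-2-oxo-2H-chromen-6-yl)[(4S)-2,2,5,5-tetramethyl-1,3-dioxolan-4-yl]methyl 3-methylbutanoate F5 with the regiochemistry fixed by protection. AcOH/H2O (4:1, 40 °C) then releases 13.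

3. Step 2 (215 °C one-pot; incomplete E→Z isomerisation or thermal loss of material; steps 1 and 4 are routine by comparison). Fallback setting out from 4 and returning at 8: Knoevenagel condensation of 4 with Meldrum's acid (cat. piperidinium acetate, EtOH, reflux) lactonises directly to 6-bromo-7-methoxy-2-oxo-2H-chromene-3-carboxylic acid F6, with no alkene isomerisation needed. Ag2CO3-catalysed protodecarboxylation (AcOH, DMSO, 120 °C) then gives 8.

**Further compounds**
F1 | step 3 | dimethyl (4S,5S)-2,2-dimethyl-1,3-dioxolane-4,5-dicarboxylate (purchased) | COC(=O)[C@@H](OC1(C)C)[C@H](O1)C(=O)OC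
F2 | step 3 | (4S,5S)-5-(methoxycarbonyl)-2,2-dimethyl-1,3-dioxolane-4-carboxylic acid | OC(=O)[C@@H](OC1(C)C)[C@H](O1)C(=O)OC
F3 | step 3 | (4S,5S)-5-(2-hydroxypropan-2-yl)-2,2-dimethyl-1,3-dioxolane-4-carboxylic acid | OC(=O)[C@@H](OC1(C)C)[C@H](O1)C(C)(C)O
F4 | step 5 | 6-{(R)-hydroxy[(4S)-2,2,5,5-tetramethyl-1,3-dioxolan-4-yl]methyl}-7-methoxy-2H-chromen-2-one | COc1cc2oc(=O)ccc2cc1[C@@H](O)[C@H](OC3(C)C)C(C)(C)O3
F5 | step 5 | (R)-(7-methoxy-2-oxo-2H-chromen-6-yl)[(4S)-2,2,5,5-tetramethyl-1,3-dioxolan-4-yl]methyl 3-methylbutanoate | COc1cc2oc(=O)ccc2cc1[C@@H](OC(=O)CC(C)C)[C@H](OC3(C)C)C(C)(C)O3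
F6 | step 2 | 6-bromo-7-methoxy-2-oxo-2H-chromene-3-carboxylic acid | COc1cc2oc(=O)c(C(=O)O)cc2cc1Br
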